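**Plan**

1. Drimane numbering is used: ring A = C1–C5 + C10 (gem-dimethyl at C4), ring B = C5–C10, C11 on C9, C12 on C8. Retrosynthetic cuts, in order: the C6–O acyl bond and the C12 oxidation level (C12 stays an acetal until the end); C4–CH3; C4=C5 (ring A); C10–C1; C7–C8 and C9–C10 (ring B).
2. Forward: ring B is made first by Diels–Alder reaction of a 1-methoxy-3-silyloxy diene with a chiral 5-alkoxybutenolide, giving a cis-fused lactone enone. The C1–C4 chain is then added to C10 by 1,4-addition, and ring A is closed last by aldol condensation of C5 onto the C4 ketone.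
3. Feature that makes the closure possible: at that stage the C6 oxygen of ring B is a ketone standing 1,7 to the C4 carbonyl (C6–C5–C10–C1–C2–C3–C4). C5 is therefore the enol carbon, and the new ring is a 1-acyl-2-methylcyclohexene whose β-carbon (C4) then accepts the second methyl.
4. The closure is deliberately carried through to sp2 C5. A carbon tethered to C10 can reach C5 only on the face of that tether (cis fusion), so H-5 is put on afterwards under kinetic control.
5. Stereochemistry: C8 and C9 (cis, absolute) come from the menthyloxy auxiliary in the cycloaddition; C10 from addition anti to the lactone; C5 from α-face protonation anti to the C10 methyl; C6 from α-face hydride delivery.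
6. The C12 acetal keeps C12 from lactonising with the 6β-oxygen. After esterification it is hydrolysed and oxidised to the cis-anhydride, which water opens to the diacid.

Key step: step 4

Remark: (5S)-5-(d-menthyloxy)furan-2(5H)-one (3) and (2E,4E,6E)-octa-2,4,6-trienoic acid (16) are taken as purchasable; α/β descriptors refer to the drimane numbering above, with the C10 methyl β.

**Step 1**
Reactants: 1 (E)-4-methoxypent-3-en-2-one
Product: 2 (E)-4-methoxy-2-(trimethylsilyloxy)penta-1,3-diene
Conditions: LDA, THF, –78 °C; TMSCl, –78 °C → rt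
Reagents that add atoms: chlorotrimethylsilane, C[Si](C)(C)Cl
Why: Kinetic deprotonation of the methyl ketone at the α′-methyl followed by O-silylation (silyl enol ether formation) should give the cross-conjugated 2-silyloxy diene, the C3=C4 geometry being retained and of no later consequence.

**Step 2**
Reactants: 2 (E)-4-methoxy-2-(trimethylsilyloxy)penta-1,3-diene; 3 (5S)-5-(d-menthyloxy)furan-2(5H)-one
Product: 5 ring-B enone lactone acetal, via silyl enol ether cycloadduct 4 (not isolated)
Conditions: PhMe, 110 °C, sealed tube; then 0.1 M HCl, THF, 0 °C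
Reagents that add atoms: none
Why: A thermal Diels–Alder reaction in which the diene adds to the butenolide face anti to the menthyloxy group, its CH2 terminus (C7) bonding to the β-carbon (C8) and its methoxy-bearing terminus (C10) to the α-carbon (C9), should set C8 and C9 (cis fusion, absolute configuration from the auxiliary), after which mild acid cleaves the silyl enol ether and eliminates methanol to the C5=C10 enone, erasing the C10 centre of 4.

**Step 3**
Reactants: 5 ring-B enone lactone acetal; 6 2-(3-chloropropyl)-2-methyl-1,3-dioxolane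
Product: 9 C10-quaternary keto ketal, via Grignard reagent 7 (not isolated), via trimethylsilyl enol ether 8 (not isolated)
Conditions: 6, Mg, THF, 45 °C; then CuBr·SMe2 (cat.), TMSCl, HMPA, THF, –78 °C, add 5; aq. citric acid, 0 °C
Reagents that add atoms: none
Why: Copper-catalysed, TMSCl-accelerated 1,4-addition of the Grignard reagent to the β-methyl enone should create the quaternary C10 by attack on the convex α-face, anti to the cis-fused lactone and trans to the C9–C11 bond, so that the C10 methyl ends β (cis to C11), the silyl enol ether being cleaved on work-up.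

**Step 4**
Reactants: 9 C10-quaternary keto ketal
Product: 12 tricyclic C4=C5 enone, via diketone 10 (not isolated), via aldol 11 (not isolated)
Conditions: TsOH·H2O (cat.), acetone/H2O, 40 °C; then PhMe, 100 °C, Dean–Stark
Reagents that add atoms: none
Why: Acid first exchanges the dioxolane to unveil the C4 methyl ketone (10); the C5 enol of the C6 ketone then adds to C4, and the tertiary aldol 11 loses water to the conjugated C4=C5 enone, the closest precedent being the cyclodehydration of a 1,7-diketone to a 1-acyl-2-methylcyclohexene (the aldol stage of a Robinson-type annulation). Ring A is closed in the 6-(enolexo)-exo-trig mode, C5 attacking the C4 carbonyl through a chair-like array. No stereocentre is created in 12, and this is intended: a carbon tethered to C10 can reach C5 only on the tether face (cis fusion), so the C4 and C5 centres of 11 are erased and the ring-fusion hydrogen is introduced afterwards. The selectivity needed is constitutional: of the four enol/carbonyl pairings only C5→C4 gives a six-membered aldol that can dehydrate into conjugation, whereas C3→C6 gives a bridgehead aldol that can only revert and C7→C4 or CH3→C6 would need eight-membered rings, so the reversible aldols should drain into 12. C10 is quaternary and C8/C9 are held in the cis-fused lactone, so the existing centres should survive the acid.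

**Step 5**
Reactants: 12 tricyclic C4=C5 enone
Product: 14 trans-fused 6-ketone, via trimethylsilyl enol ether 13 (not isolated)
Conditions: Me2CuLi (from MeLi, CuI), TMSCl, Et2O/THF, –78 → –20 °C; then 1 M HCl, THF, –20 → 0 °C
Reagents that add atoms: lithium dimethylcuprate, [Li+].C[Cu-]C (made in the flask from methyllithium, [Li]C)
Why: Conjugate addition of the cuprate to the s-cis, pulegone-like enone should install the second C4 methyl and give the C5=C6 silyl enol ether, whose kinetic C-protonation on the α-face, anti to the axial C10 methyl and the β-lactone, should give the trans ring fusion (5α-H); equilibrating conditions are avoided afterwards because the cis-fused epimer may be the more stable one.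

**Step 6**
Reactants: 14 trans-fused 6-ketone
Product: 15 6β-alcohol
Conditions: NaBH4, CeCl3·7H2O, MeOH/THF, –40 → 0 °C
Reagents that add atoms: none
Why: Luche reduction under near-neutral conditions that do not enolise C5 should deliver hydride to C6 from the α-face, the β-face being blocked by the axial C10 and C4β methyls and by C12, to give the axial 6β-alcohol.

**Step 7**
Reactants: 15 6β-alcohol; 16 (2E,4E,6E)-octa-2,4,6-trienoic acid
Product: 18 6β-trienoate, via mixed anhydride 17 (not isolated)
Conditions: 2,4,6-Cl3C6H2COCl, Et3N, THF, rt; then 15, DMAP, PhMe, 50 °C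
Reagents that add atoms: none
Why: Yamaguchi esterification through the mixed anhydride with DMAP should acylate the hindered axial alcohol with retention at C6 and without change of the triene geometry, and because C12 is an acetal at this stage no lactone can form with the 6β-oxygen.

**Step 8**
Reactants: 18 6β-trienoate
Product: 19 C12 lactol
Conditions: TFA/H2O/THF, 0 °C → rt
Reagents that add atoms: water, O
Why: Acid-catalysed acetal hydrolysis through the C12 oxocarbenium ion should release menthol and give the lactol, which is expected to stay ring-closed and cis-fused and so to shield C8 from epimerisation, while the hindered trienoate is stable to aqueous acid.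

**Step 9**
Reactants: 19 C12 lactol
Product: 21 target diacid, via cyclic anhydride 20 (not isolated)
Conditions: Dess–Martin periodinane, CH2Cl2, rt; then THF/H2O, rt
Reagents that add atoms: water, O
Why: Oxidation of the lactol C–H with the hypervalent iodine reagent, as in lactol-to-lactone oxidations, should give the cis-fused cyclic anhydride, which holds C8 and C9 cis and is opened by water to the diacid without affecting the C6 ester.

**Compound list**

1 | (E)-4-methoxypent-3-en-2-one | CO/C(C)=C/C(C)=O | starting material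
2 | (E)-4-methoxy-2-(trimethylsilyloxy)penta-1,3-diene | C=C(O[Si](C)(C)C)/C=C(/OC)C | intermediate
3 | (5S)-5-{[(1S,2R,5S)-5-methyl-2-(propan-2-yl)cyclohexyl]oxy}furan-2(5H)-one, (5S)-5-(d-menthyloxy)-2(5H)-furanone | O=C1C=C[C@@H](O[C@H]2C[C@@H](C)CC[C@@H]2C(C)C)O1 | starting material
4 | (3S,3aS,7aS)-7-methoxy-7-methyl-3-(d-menthyloxy)-5-(trimethylsilyloxy)-3a,4,7,7a-tetrahydro-2-benzofuran-1(3H)-one, both C7 epimers (cis-fused; menthyloxy anti to the carbocycle) | C[Si](C)(C)OC=1C[C@H]([C@@H](O[C@H]4C[C@@H](C)CC[C@@H]4C(C)C)OC3=O)[C@H]3C(C)(OC)C=1 | intermediate (not isolated)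
5 | (3S,3aS,7aS)-3-(d-menthyloxy)-7-methyl-3a,4-dihydro-2-benzofuran-1,5(3H,7aH)-dione (ring B as C5=C10 enone, cis-fused lactone acetal) | O=C1C[C@H]([C@@H](O[C@H]4C[C@@H](C)CC[C@@H]4C(C)C)OC3=O)[C@H]3C(C)=C1 | intermediate
6 | 2-(3-chloropropyl)-2-methyl-1,3-dioxolane | CC1(CCCCl)OCCO1 | starting material
7 | [3-(2-methyl-1,3-dioxolan-2-yl)propyl]magnesium chloride | CC1(CCC[Mg]Cl)OCCO1 | intermediate (not isolated)
8 | trimethylsilyl enol ether (C5=C6) of 9 | C[Si](C)(C)OC=1C[C@H]([C@@H](O[C@H]4C[C@@H](C)CC[C@@H]4C(C)C)OC3=O)[C@H]3[C@@](C)(CCCC5(C)OCCO5)C=1 | intermediate (not isolated)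
9 | (3S,3aS,7S,7aS)-3-(d-menthyloxy)-7-methyl-7-[3-(2-methyl-1,3-dioxolan-2-yl)propyl]hexahydro-2-benzofuran-1,5-dione (C10 methyl cis to the lactone carbonyl carbon C11) | O=C1C[C@H]([C@@H](O[C@H]4C[C@@H](C)CC[C@@H]4C(C)C)OC3=O)[C@H]3[C@@](C)(CCCC5(C)OCCO5)C1 | intermediate
10 | (3S,3aS,7S,7aS)-3-(d-menthyloxy)-7-methyl-7-(4-oxopentyl)hexahydro-2-benzofuran-1,5-dione | O=C1C[C@H]([C@@H](O[C@H]4C[C@@H](C)CC[C@@H]4C(C)C)OC3=O)[C@H]3[C@@](C)(CCCC(C)=O)C1 | intermediate (not isolated)
11 | aldol: 4-hydroxy-4-methyl tricycle with the C4–C5 bond formed (C4 and C5 epimers) | O=C1C[C@H]([C@@H](O[C@H]4C[C@@H](C)CC[C@@H]4C(C)C)OC3=O)[C@H]3[C@@]2(C)CCCC(C)(O)C12 | intermediate (not isolated)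
12 | (12S)-12-(d-menthyloxy)-6-oxo-13-nordrim-4-en-11,12-olide (C4=C5 enone; 8α-H, 9α-H, 10β-CH3) | O=C1C[C@H]([C@@H](O[C@H]4C[C@@H](C)CC[C@@H]4C(C)C)OC3=O)[C@H]3[C@@]2(C)CCCC(C)=C12 | intermediate
13 | 6-(trimethylsilyloxy)drim-5-ene derivative of 14 (C5=C6 silyl enol ether) | C[Si](C)(C)OC=1C[C@H]([C@@H](O[C@H]4C[C@@H](C)CC[C@@H]4C(C)C)OC3=O)[C@H]3[C@@]2(C)CCCC(C)(C)C=12 | intermediate (not isolated)
14 | (12S)-12-(d-menthyloxy)-6-oxodrimane-11,12-olide (trans-decalin: 5α-H, 10β-CH3; 8α-H, 9α-H, lactone cis-fused on the β-face) | O=C1C[C@H]([C@@H](O[C@H]4C[C@@H](C)CC[C@@H]4C(C)C)OC3=O)[C@H]3[C@@]2(C)CCCC(C)(C)[C@H]12 | intermediate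
15 | (12S)-6β-hydroxy-12-(d-menthyloxy)drimane-11,12-olide (6R; otherwise as 14) | O[C@@H]1C[C@H]([C@@H](O[C@H]4C[C@@H](C)CC[C@@H]4C(C)C)OC3=O)[C@H]3[C@@]2(C)CCCC(C)(C)[C@H]12 | intermediate
16 | (2E,4E,6E)-octa-2,4,6-trienoic acid | C/C=C/C=C/C=C/C(=O)O | starting material
17 | (2E,4E,6E)-octa-2,4,6-trienoic 2,4,6-trichlorobenzoic anhydride | C/C=C/C=C/C=C/C(=O)OC(=O)c1c(Cl)cc(Cl)cc1Cl | intermediate (not isolated)
18 | (12S)-12-(d-menthyloxy)-6β-[(2E,4E,6E)-octa-2,4,6-trienoyloxy]drimane-11,12-olide | C/C=C/C=C/C=C/C(=O)O[C@@H]1C[C@H]([C@@H](O[C@H]4C[C@@H](C)CC[C@@H]4C(C)C)OC3=O)[C@H]3[C@@]2(C)CCCC(C)(C)[C@H]12 | intermediate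
19 | 12-hydroxy-6β-[(2E,4E,6E)-octa-2,4,6-trienoyloxy]drimane-11,12-olide (lactol, C12 epimers) | C/C=C/C=C/C=C/C(=O)O[C@@H]1C[C@H](C(O)OC3=O)[C@H]3[C@@]2(C)CCCC(C)(C)[C@H]12 | intermediate
20 | 6β-[(2E,4E,6E)-octa-2,4,6-trienoyloxy]drimane-11,12-dioic anhydride (cis-fused, 8α-H, 9α-H) | C/C=C/C=C/C=C/C(=O)O[C@@H]1C[C@H](C(=O)OC3=O)[C@H]3[C@@]2(C)CCCC(C)(C)[C@H]12 | intermediate (not isolated)
21 | (1S,2S,4R,4aS,8aS)-5,5,8a-trimethyl-4-[(2E,4E,6E)-octa-2,4,6-trienoyloxy]decahydronaphthalene-1,2-dicarboxylic acid (drimane numbering: 5S,6R,8S,9S,10S) | C/C=C/C=C/C=C/C(=O)O[C@@H]1C[C@H](C(=O)O)[C@H](C(=O)O)[C@@]2(C)CCCC(C)(C)[C@H]12 | target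

**Totals**

Total step count: 9. Longest linear sequence: 9 steps (1 → 2 → 5 → 9 → 12 → 14 → 15 → 18 → 19 → 21); compounds 3, 6 and 16 enter as purchased materials.

**Steps most likely to fail**

Step 5. Methyl transfer to the fully substituted enone may be slow. Beyond that, C5 may be protonated on the wrong face, or lost by enolisation toward the cis-fused ketone during the protic quench. The fallback delivers hydrogen to C5 as an atom instead of a proton. It sets out from 13, which is used crude and treated with N-bromosuccinimide (THF, –78 °C). Electrophilic bromination of the silyl enol ether should give the 5-bromo-6-ketone F1. F1 is then reduced with Bu3SnH and AIBN (PhH, 80 °C), the planar α-keto radical at C5 being expected to take hydrogen from the less hindered α-face. The route is rejoined at 14.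

Step 3. The organometallic may deprotonate C9 (γ to the ketone, α to the lactone) instead of adding, may attack the lactone carbonyl, or may add with insufficient facial selectivity at C10. The fallback sets C10 in the cycloaddition instead. It sets out from 7 (made from 6), which is converted to the alkylcopper (CuBr·SMe2, Et2O/Me2S, –45 °C) and added syn across propyne. The alkenylcopper is trapped with acetyl chloride (Pd(PPh3)4 cat.) to give (Z)-4-methyl-7-(2-methyl-1,3-dioxolan-2-yl)hept-3-en-2-one F2. Kinetic silylation (LDA, TMSCl, THF, –78 °C) gives the (Z)-2-(trimethylsilyloxy)-1,3-diene F3. F3 is heated with 3 (PhMe, 110–130 °C); an endo cycloaddition anti to the menthyloxy group should place the outside methyl cis to C11. The route is rejoined at 8, which gives 9 on the same acidic work-up.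

Step 7. Acylation of the axial alcohol, which is flanked by two axial methyl groups, may be slow, and the activated trienoic acid may decompose or oligomerise. The fallback builds the trienoate on the alcohol from a small acyl group. It sets out from 15, which is esterified with diethylphosphonoacetic acid (DCC, DMAP, CH2Cl2) to the 6β-(diethylphosphonoacetate) F4. A Horner–Wadsworth–Emmons reaction with (2E,4E)-hexa-2,4-dienal (LiCl, DBU, MeCN) should form the 2E double bond. The route is rejoined at 18.

**Further compounds**

F1 | step 5 | (12S)-5-bromo-12-(d-menthyloxy)-6-oxodrimane-11,12-olide | O=C1C[C@H]([C@@H](O[C@H]4C[C@@H](C)CC[C@@H]4C(C)C)OC3=O)[C@H]3[C@@]2(C)CCCC(C)(C)C12Br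
F2 | step 3 | (Z)-4-methyl-7-(2-methyl-1,3-dioxolan-2-yl)hept-3-en-2-one | CC(=O)/C=C(C)\CCCC1(C)OCCO1
F3 | step 3 | (Z)-4-methyl-7-(2-methyl-1,3-dioxolan-2-yl)-2-(trimethylsilyloxy)hepta-1,3-diene | C=C(O[Si](C)(C)C)/C=C(C)\CCCC1(C)OCCO1
F4 | step 7 | (12S)-6β-[(diethoxyphosphoryl)acetoxy]-12-(d-menthyloxy)drimane-11,12-olide | CCOP(=O)(CC(=O)O[C@@H]1C[C@H]([C@@H](O[C@H]4C[C@@H](C)CC[C@@H]4C(C)C)OC3=O)[C@H]3[C@@]2(C)CCCC(C)(C)[C@H]12)OCC
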